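(All runs were computed from invented constants.)

Per minute and per millimolar of precatalyst charged: in these units the flask below can be reckoned from the earlier runs.

the same everywhere: gas 42 mM (held)
- eta: left-handed substrate 0.25 M; right-handed substrate 0.25 M; precatalyst 0.13 mol%; run made earlier
- zeta: left-handed substrate 0.38 M; right-handed substrate 0.38 M; precatalyst 0.13 mol%; run made earlier
- epsilon: left-handed substrate 0.50 M; right-handed substrate 0.50 M; precatalyst 0.065 mol%; run made earlier
- flask: left-handed substrate 0.50 M; right-handed substrate 0.50 M; precatalyst 0.13 mol%; time 50 min

| run | time / min | left-handed substrate / % | right-handed substrate / % |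
|---|---|---|---|
| eta | 4.00 | 47 | 48 |
| eta | 8.00 | 47 | 44 |
| eta | 15.0 | 41 | 38 |
| eta | 25.0 | 33 | 35 |
| eta | 50.0 | 21 | 23 |
| zeta | 10.0 | 41 | 41 |
| zeta | 20.0 | 31 | 36 |
| zeta | 30.0 | 25 | 26 |
| zeta | 40.0 | 19 | 22 |
| zeta | 50.0 | 13 | 13 |
| epsilon | 4.00 | 48 | 46 |
| epsilon | 8.00 | 45 | 46 |
| epsilon | 15.0 | 41 | 39 |
| epsilon | 25.0 | 32 | 35 |
| epsilon | 50.0 | 23 | 24 |

(each reading ± 1.5 percentage points)

- catalyst is single-handed; left-handed substrate and right-handed substrate are mirror images of each other, charged as a racemate, each of them at the stated concentration
- the analysis behind the earlier runs scatters by 1.5 percentage points, standard deviation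
- at the start none of the gas is in solution
- an excess is below zero if the other one leads

- part of the left-handed substrate and right-handed substrate charged together that has reacted at 50 min
- excess of left-handed product over right-handed product in the product at 50 min
- excess of right-handed substrate over left-handed substrate among what is left of the two at 50 min

Take first the main step by itself, with substrate falling in proportion to itself while the held gas and the catalyst stay constant: a pseudo-first-order fall. Eta and epsilon hold the same [precatalyst], 0.325 mM and 0.325 mM, and epsilon has twice the substrate of eta. From what remains at 50.0 min, their constants read 0.0164 /min and 0.0151 /min, a difference inside the scatter, so within that scatter the constant does not follow the substrate in these two runs.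

Now add the catalyst. Zeta, with 0.494 mM, gives 0.0269 /min from its reading at the same time. That constant stands 1.64 times eta's on 1.52 times the [precatalyst]; zeta differs from eta in substrate as well, but eta and epsilon showed no effect of substrate, so the constant is read as tracking the precatalyst charged. Dividing each constant by its [precatalyst] and averaging the three gives the turnover constant, the logarithmic fall of substrate per minute and per millimolar of precatalyst charged: 0.0505 /mM/min.

The rest enters as corrections. The start, with no gas yet in solution, is already averaged into constants read over the whole 50.0 min. At that time the two substrates differ by 2 percentage points in eta, 0 points in zeta and 1 point in epsilon, against a scatter of 1.5 points per reading, so one substrate pool serves. No run reports product, so I commit to no product excess. For the flask, [precatalyst] is 0.650 mM, which gives my conversion of 80.6%.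

The forecast gives 80%, 0.8% and 3.2%, and says of the two excesses: “Both are uncertain and could be zero.”

The flask gives 77.6%, 46.4% and 0.408%.

    gas ⇌ reagent, rate k1*(csat - [reagent]) (kL = 0.0277 /s)
    left-handed substrate ⇌ right-handed substrate (k = 0.0341 /s)
    reagent + catalyst + left-handed substrate → catalyst + left-handed product (k = 139 /M²/s)
    catalyst ⇌ dormant form (K = 0.888, k = 0.0132 /s)
    reagent + catalyst + right-handed substrate → catalyst + right-handed product (k = 50.6 /M²/s)
    precatalyst ⇌ catalyst (K = 0.515, k = 0.00332 /s)

The flask's own turnover constant comes to 0.0460 /mM/min. At 50.0 min the flask holds 11.2% left-handed and 11.2% right-handed substrate beside 56.8% left-handed and 20.8% right-handed product, and the exchange of the substrates, by that step alone and both ways together, relaxes with a half-life of 0.169 min, far shorter than the run. The neighbour flask, charged with 0.078 mol% of precatalyst, has [precatalyst] 0.390 mM, so the turnover constant gives it 62.7%. That neighbour reaches 61.4%, with a product excess of 46.5%.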